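Divide first.

all flasks: free catalyst 8.00 × 10⁻⁴ M

| flask | substrate | coupling partner | product | time |
|---|---|---|---|---|
| Wednesday's | 0.400 M | 0.480 M |  |  |
| Sunday's | 0.200 M | 0.280 M |  |  |
| Saturday's | 0.400 M | 0.480 M | 0.200 M |  |
| Friday's | 1.60 M | 0.480 M |  | 6.4 h |

| Wednesday's run: time / h | Wednesday's run: [product] / M | Sunday's run: time / h | Sunday's run: [product] / M | Saturday's run: time / h | Saturday's run: [product] / M |
|---|---|---|---|---|---|
| 1.3 | 0.2608 | 1.3 | 0.1059 | 1.3 | 0.4636 |
| 2.6 | 0.3042 | 2.6 | 0.1273 | 2.6 | 0.5069 |
| 3.8 | 0.3197 | 3.8 | 0.1388 | 3.8 | 0.5210 |
| 5.1 | 0.3349 | 5.1 | 0.1427 | 5.1 | 0.5320 |
| 6.4 | 0.3389 | 6.4 | 0.1512 | 6.4 | 0.5378 |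

(standard deviation of a reading: 0.002 M)

- Overall: substrate + coupling partner -> product, with free catalyst as catalyst.
- Constant volume, constant temperature.
- Bound and free are read together.
- "The second partner" is coupling partner.

- the Sunday's run starts with 0.200 M less of substrate and of coupling partner than the Wednesday's run, and with no product. Compared where both hold the same amount of substrate, once fifteen percent of what the Sunday's run was charged with has turned into product, is the Sunday's run faster, slower or alike (within a tenth)?
- product in the Friday's run at 6.4 h, as a share of the substrate charged
- which of these the readings show (the catalyst dies in pairs / nothing beyond the main steps / the second partner pairs with itself / the catalyst wakes slowly)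

Friday's flask is charged with less coupling partner than substrate, so the partner is the limiting reagent, and product can come to at most 30.0% of the substrate charged.

Whether it gets there by 6.4 h needs one more number, which you can read from Wednesday's run. Take the rate, as my working assumption, as proportional to substrate and to partner. The logarithm of the ratio of the two fractions left then grows in step with the gap between the two charges. That logarithm divided by the gap, at a given clock time, I call the dose. At its last reading, Wednesday's run has 29.4% of its partner and 15.3% of its substrate left, with a gap of 0.0800 M, so the dose read there is 8.18 /M.

Friday's gap is 1.12 M. If Friday's flask takes the same dose by the same clock time, then with 70.0% of the substrate left at the ceiling I reckon the partner down to 0.00733% of its charge. My reckoning therefore gives 30.0%.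

The forecast says faster and the catalyst dies in pairs, and for Friday's flask 30% (from 29.3% to 30.1%), on the ground that “the partner is essentially exhausted”.

The simulation gives 30.0% for Friday's flask. Sunday's run comes out faster, at 1.6 times the rate of Wednesday's run at the point asked, where both hold the same amount of substrate, and the readings show that the catalyst dies in pairs.

    free catalyst + substrate ⇌ catalyst-substrate complex, settled at all times (0.5030 /M)
    catalyst-substrate complex + coupling partner ⇌ ternary complex, settled at all times (7.400 /M)
    ternary complex → product + free catalyst (1904 /h)
    2 free catalyst → 2 spent catalyst (1289 /M/h)

Friday's 30.0% does not move when the step that turns free catalyst into spent catalyst is taken away. Sunday's run has the same gap as Wednesday's, so Wednesday's dose of 8.18 /M gives it 76.4% of its substrate as product at 6.4 h, and the reading there is 75.6%.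

The readings are calculated with constants of no real substance; scatter was added.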